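## Structural features

The target is an icetexane (9(10→20)-abeo-abietane). Ring A (C1–C5, C10) is a cyclohexane, ring B (C5, C6, C7, C8, C9, C20, C10) is seven-membered, and ring C (C8, C9, C11–C14) is a 12-hydroxy-13-isopropyl-1,4-benzoquinone. A γ-lactone (C19 carbonyl on C4, ring oxygen on C6) is cis-fused to ring A across C4–C5; because C6 also starts the C6=C7 double bond it is an enol lactone with the aryl carbon C8 trans to the ring oxygen. Ring B therefore holds three double bonds (C6=C7, C8=C9, C10=C20) around one sp3 atom, C5, and is cross-conjugated with the quinone. The stereocentres are the quaternary C4 (methyl and C19), its neighbour C5 (hydrogen cis to the methyl) and the allylic carbinol C1, whose hydroxyl lies on the lactone face; the configuration is 1R,4S,5R. The enol lactone is an acyl donor that also hydrates to the hemiketal, the hydroxyquinone does not tolerate strong base, nucleophiles or reductants, and the C5 hydrogen is a cycloheptatriene hydrogen that can migrate on heating. The real difficulty is to close ring B with C10=C20 placed exocyclic to ring A while the E enol lactone and the C5 configuration stay intact. The key step uses the fact that C10 is α to the C1 carbonyl and C20 is benzylic on ring C: both can be tied through one sulfonyl group into an eight-membered ring (C5, C6, C7, C8, C9, C20, S, C10), which contracts to ring B with loss of SO2.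

## Logic of the disconnections

27 to 24. The O12–H, the two quinone carbonyls and the C1–H bond are traced back to a methyl ether, a trimethoxyarene and a C1 ketone. 26 keeps the 12-methyl ether, 25 masks the quinone as an oxidisable arene and 24 carries the ketone that the key step needs. This removes every sensitive group of ring C from the ring-forming chemistry. The forward steps must hydrolyse a vinylogous ester beside an enol lactone, oxidise with tetravalent cerium without touching the allylic alcohol, and deliver hydride to the face of C1 opposite the lactone.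

24 to 22. The C10=C20 bond is cut and each carbon is attached to sulfur, with chlorine on C20, giving 22 by way of 23. A direct seven-membered carbon–carbon closure becomes two carbon–sulfur bonds and a 1,3-elimination. The forward step needs a base weak enough to spare the enol lactone; this is met because C10–H of 22 is flanked by ketone and sulfone. It also needs carbon, not oxygen, of the resulting enolate to attack C20.

22 to 19. The C20–Cl bond is removed. Direct chlorination of 19 would go to the far more acidic C10, so C10 is first silenced as the enol silyl ether 20; the only sulfonyl-activated sp3 C–H left is then benzylic C20, which is metalated and chlorinated (21) before the ketone is released. The demand is clean α′-metalation without touching the allylic C2 hydrogens.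

19 to 17. The S–C10 bond is cut to a benzylic sulfinate (18, released from a fluoride-labile sulfone) and a secondary α-bromo ketone. The sulfone arrives at the right oxidation level, so no oxidant has to meet the enol lactone. The forward step must close an eight-membered ring by S-alkylation under conditions that do not eliminate HBr.

17 to 16. The C10–Br bond is traced to the C1=C10 enol silyl ether of 16. This enol ether is what makes C10, and not C2, the functionalised α-carbon; the forward step is a bromination that must prefer it over the enol lactone alkene.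

16 to 15 and 7. The C7–C8 bond and the O–C6 bond are cut together, leading to an aryl iodide and a 4-alkynoic acid. Anti addition of carboxylate and arylpalladium across the alkyne fixes the E geometry, which olefination of a C6 carbonyl could not guarantee. The demand is oxidative addition of a hindered, electron-rich aryl iodide.

15 to 8, 9 and 12. In 13 the bonds C2–C3 and C4–C5 are cut (Diels–Alder), giving diene 11 and 12. With C5 and C10 as diene carbons the new enol ether lies between C1 and C10, C4 and C5 are set cis by the endo mode, and C6/C7 come in as the alkyne. A cycloaddition that delivers C4 and C5 together from a methylmaleic dienophile would fix the cis fusion as well, but it leaves the enol ether on the C2 side and a carbonyl at C6. The forward step needs facial control by a chiral Lewis acid; 11 is cut at C10=C5 to 8 and 9.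

7 to 1. The C20–S bond, the C9–C20 bond, the C8–I bond and the isopropyl group are removed in turn (6, 5, 4, 3, 2). Each substituent enters at the position that the methoxy groups activate at that stage: lithiation between two methoxy groups, iodination at the most electron-rich free carbon, then formylation at the last free one.

## Other disconnections considered

Alternative 1: The cut removes C7–C8 and C9–C20, both bonds from ring B to ring C, in an oxidopyrylium (5+2) cycloaddition. Et3N would turn the ring-A-fused acetoxypyranone A1 into the 3-oxidopyrylium ylide, which would add across the unsubstituted C8=C9 bond of quinone A2 and, after enolisation, give the oxygen-bridged hydroquinone A3.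
- In favour: it is convergent, forms two carbon–carbon bonds and ring B in one step, and needs no methyl ethers on ring C, so no oxidative demethylation at the end.
- Against: the orientation of the ylide across C8=C9 is decided only by the remote methoxy and isopropyl groups, so the regioisomer with C7 on C9 should compete. A3 has C5=C10, a C6 ketone and a C7–O–C20 bridge; both bridge C–O bonds must be cleaved, the C5 hydrogen introduced cis to the methyl, C10=C20 and C6=C7 created and the ester turned into the enol lactone.
- Comparison: on structure A3 reaches the full carbon skeleton earlier, a point on which it is better. On mechanism a concerted cycloaddition is as dependable as a 1,3-elimination (equal), but its regiochemistry is open, whereas the sulfone contraction can only give C10=C20. On step economy it is shorter up to the skeleton and longer after it, and C5 would still be unset.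

Alternative 2: The cut removes C3–C4 and C5–C10 in an intramolecular Diels–Alder reaction of A4. The butenolide C4=C5 bond is the dienophile and the 2-silyloxydiene is tethered through C20, ring C and C7; heat or Me2AlCl would give A5.
- In favour: rings A and B and the stereocentres C4 and C5 form together, and the absolute sense comes from the menthyloxy group on C6 (from whichever menthol enantiomer gives the 4S adduct), which is lost later when the enol lactone is made. This is better than the chosen plan in stereochemical economy, since there C4 and C5 are set in a separate catalysed cycloaddition. Both plans use a Diels–Alder reaction for ring A (equal).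
- Against: the dienophile is trisubstituted and flanked by the quaternary ketal C6, and the tether has to close a seven-membered ring, so forcing conditions would meet a labile silyl dienol ether. A5 has C7H2, C20H2 and C10–H, and its enol ether points to C2. C10=C20 must then be introduced by dehydrogenation with regiocontrol against C2 and C5, and menthol must be lost towards C7 and not C5.
- Comparison: the alternative builds more rings per step. The chosen plan places the C10=C20 alkene unambiguously through the position of sulfur and has the C6=C7 geometry fixed before ring B exists; in step count the two should be similar once the dehydrogenations are included.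

Alternative 3: The cut removes C5–C6 and C5–C10 in a transannular Buchner reaction. Tosylhydrazone A6 would give the diazoalkane, Rh2(OAc)4 would form the carbene, which adds across the aromatic C6–C10 bond; the norcaradiene then opens to A7.
- In favour: the γ-lactone, ring A and ring B arise in one step, the three double bonds of ring B appear at their final positions and C5 is created in the key step. In bond economy and in setting C5 it is better than the chosen plan, whose key step forms one bond and no stereocentre.
- Against: the carbene has no acceptor group, so azine formation, 1,2-shift of a C4 substituent and C–H insertion compete. Addition across C6–C7 would give a regioisomeric cycloheptatriene, and 1,5-hydrogen shifts could move the C5 hydrogen. A6 is an eight-membered aryl lactone carrying a quinone bisketal and is itself hard to make.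
- Comparison: both plans reach ring B by reorganising a ring closed in another way (equal in concept). The chosen plan relies on stepwise, well-understood displacements at sulfur; the alternative would be much shorter if the carbene behaved.

Key step: step 16

Remark: atom numbers are those of the icetexane skeleton. The sense of induction of the oxazaborolidinium catalyst in step 9 is assigned from the usual model for 2-substituted acroleins; the (S)-catalyst is written, and its antipode is to be used if the opposite face is delivered.

## Route

Step 1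
Reactants: 1 1,2,4-trimethoxybenzene
Product: 2 2-(2,3,6-trimethoxyphenyl)propan-2-ol
Conditions: n-BuLi, THF, 0 °C to rt; acetone, −78 °C to rt
Reagents that add atoms: acetone CC(C)=O
Why: Directed ortho-lithiation takes place at the carbon between two methoxy groups, and the aryllithium adds to acetone.

Step 2
Reactants: 2 2-(2,3,6-trimethoxyphenyl)propan-2-ol
Product: 3 1,2,4-trimethoxy-3-(propan-2-yl)benzene
Conditions: Et3SiH, TFA, CH2Cl2, 0 °C
Reagents that add atoms: none
Why: Ionic hydrogenation: the tertiary benzylic cation formed in acid is reduced by the silane.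

Step 3
Reactants: 3 1,2,4-trimethoxy-3-(propan-2-yl)benzene
Product: 4 1-iodo-2,4,5-trimethoxy-3-(propan-2-yl)benzene
Conditions: NIS, TFA (cat.), MeCN, 0 °C to rt
Reagents that add atoms: N-iodosuccinimide O=C1CCC(=O)N1I
Why: Electrophilic aromatic iodination should enter the free position that is ortho to one methoxy group and para to another (the future C8), the more activated of the two open sites.

Step 4
Reactants: 4 1-iodo-2,4,5-trimethoxy-3-(propan-2-yl)benzene
Product: 5 2-iodo-3,5,6-trimethoxy-4-(propan-2-yl)benzaldehyde
Conditions: Cl2CHOMe, TiCl4, CH2Cl2, −40 to 0 °C; H2O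
Reagents that add atoms: dichloromethyl methyl ether COC(Cl)Cl; water O
Why: Rieche formylation at the only remaining ring position (the future C9, ortho to a methoxy group) installs C20; the low temperature is chosen to disfavour attack at the iodine-bearing carbon.

Step 5
Reactants: 5 2-iodo-3,5,6-trimethoxy-4-(propan-2-yl)benzaldehyde
Product: 6 trimethyl[2-({[2-iodo-3,5,6-trimethoxy-4-(propan-2-yl)phenyl]methyl}sulfanyl)ethyl]silane
Conditions: HSCH2CH2SiMe3, Et3SiH, TFA, CH2Cl2, 0 °C to rt
Reagents that add atoms: 2-(trimethylsilyl)ethanethiol C[Si](C)(C)CCS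
Why: Reductive thioetherification: the thiol and the aldehyde give a thionium ion in acid, which the silane reduces to the benzylic sulfide.

Step 6
Reactants: 6 trimethyl[2-({[2-iodo-3,5,6-trimethoxy-4-(propan-2-yl)phenyl]methyl}sulfanyl)ethyl]silane
Product: 7 trimethyl[2-({[2-iodo-3,5,6-trimethoxy-4-(propan-2-yl)phenyl]methyl}sulfonyl)ethyl]silane
Conditions: (NH4)6Mo7O24·4H2O (cat.), 30% H2O2, EtOH, rt
Reagents that add atoms: hydrogen peroxide OO
Why: Molybdate-catalysed oxidation of a sulfide to the sulfone, which should leave the aryl iodide and the electron-rich ring alone; the 2-silylethyl sulfone is a masked benzylic sulfinate.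

Step 7
Reactants: 8 3-(trimethylsilyl)prop-2-ynal; 9 1-(triphenylphosphoranylidene)propan-2-one
Product: 10 (3E)-6-(trimethylsilyl)hex-3-en-5-yn-2-one
Conditions: CH2Cl2, rt
Reagents that add atoms: none
Why: Wittig olefination with a stabilised ylide, which should give the E enone.

Step 8
Reactants: 10 (3E)-6-(trimethylsilyl)hex-3-en-5-yn-2-one
Product: 11 triisopropyl{[(3E)-6-(trimethylsilyl)hexa-1,3-dien-5-yn-2-yl]oxy}silane
Conditions: TIPSOTf, Et3N, CH2Cl2, 0 °C
Reagents that add atoms: triisopropylsilyl trifluoromethanesulfonate CC(C)[Si](OS(=O)(=O)C(F)(F)F)(C(C)C)C(C)C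
Why: Soft enolisation and O-silylation; the methyl group is the only enolisable position, so one 2-silyloxydiene results.

Step 9
Reactants: 11 triisopropyl{[(3E)-6-(trimethylsilyl)hexa-1,3-dien-5-yn-2-yl]oxy}silane; 12 2-methylprop-2-enal (methacrolein)
Product: 13 (1S,2R)-1-methyl-4-[(triisopropylsilyl)oxy]-2-[(trimethylsilyl)ethynyl]cyclohex-3-ene-1-carbaldehyde (formyl and alkynyl cis)
Conditions: (S)-3,3-diphenyl-1-(o-tolyl)tetrahydro-1H,3H-pyrrolo[1,2-c][1,3,2]oxazaborole (20 mol%), HNTf2 (16 mol%), CH2Cl2, −78 °C
Reagents that add atoms: none
Why: Catalytic enantioselective Diels–Alder reaction of a 2-substituted acrolein bound to a chiral oxazaborolidinium ion; the silyloxy group directs C2 of the diene to the β-carbon of the enal so that C4 is para to the oxygen-bearing C1 and next to C5, and the new enol ether lies between C1 and C10. The catalyst shields one face of the enal and sets C4; the endo orientation of the formyl group sets C5 with the alkynyl group cis to the formyl group.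

Step 10
Reactants: 13 (1S,2R)-1-methyl-4-[(triisopropylsilyl)oxy]-2-[(trimethylsilyl)ethynyl]cyclohex-3-ene-1-carbaldehyde
Product: 15 (1S,2S)-2-ethynyl-1-methyl-4-[(triisopropylsilyl)oxy]cyclohex-3-ene-1-carboxylic acid (carboxyl and ethynyl cis), via silylalkynyl acid 14 (not isolated)
Conditions: NaClO2, NaH2PO4, 2-methyl-2-butene, t-BuOH/H2O, 0 °C; then K2CO3, MeOH, rt; citric acid work-up
Reagents that add atoms: sodium chlorite [Na+].[O-]Cl=O
Why: Pinnick oxidation of an aldehyde with no α-hydrogen, with a large excess of the alkene scavenger to protect the enol ether from hypochlorite; basic methanol then removes the alkynyl silyl group while the hindered triisopropylsilyl enol ether should survive.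

Step 11
Reactants: 15 (1S,2S)-2-ethynyl-1-methyl-4-[(triisopropylsilyl)oxy]cyclohex-3-ene-1-carboxylic acid; 7 trimethyl[2-({[2-iodo-3,5,6-trimethoxy-4-(propan-2-yl)phenyl]methyl}sulfonyl)ethyl]silane
Product: 16 (3E,3aR,7aS)-7a-methyl-3-{[3,4,6-trimethoxy-5-(propan-2-yl)-2-({[2-(trimethylsilyl)ethyl]sulfonyl}methyl)phenyl]methylidene}-5-[(triisopropylsilyl)oxy]-3a,6,7,7a-tetrahydro-2-benzofuran-1(3H)-one
Conditions: Pd(OAc)2 (5 mol%), PPh3, Et3N, Bu4NCl, DMSO, 50 °C
Reagents that add atoms: none
Why: Palladium-catalysed cyclisation–coupling of a 4-alkynoic acid with an aryl iodide: the arylpalladium iodide (divalent palladium) activates the alkyne, the carboxylate adds anti in a 5-exo-dig mode and reductive elimination joins C7 to C8. The aryl group therefore ends trans to the ring oxygen (E), and the cis C4/C5 relationship allows only the cis-fused lactone.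

Step 12
Reactants: 16 (3E,3aR,7aS)-enol lactone silyl enol ether
Product: 17 (3E,3aR,7aS)-4-bromo-7a-methyl-3-{[3,4,6-trimethoxy-5-(propan-2-yl)-2-({[2-(trimethylsilyl)ethyl]sulfonyl}methyl)phenyl]methylidene}-3a,4,7,7a-tetrahydro-2-benzofuran-1,5(3H,6H)-dione (epimers at the bromine-bearing carbon, C10)
Conditions: NBS, NaHCO3, THF, −78 °C
Reagents that add atoms: N-bromosuccinimide O=C1CCC(=O)N1Br
Why: Electrophilic bromination of a silyl enol ether places bromine on C10 only, because the enol ether double bond is C1=C10; the silyl enol ether is far more nucleophilic than the twisted, acyl-substituted C6=C7 alkene.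

Step 13
Reactants: 17 C10 bromo ketone
Product: 19 cyclic β-keto sulfone: (4S,5R)-11,12,14-trimethoxy-13-isopropyl C1 ketone with the 19,6-enol lactone (C6=C7), in which SO2 bridges C10 and C20 (eight-membered ring C5–C6–C7–C8–C9–C20–S–C10; C10 epimers), via benzylic sulfinate 18 (not isolated)
Conditions: (Me2N)3S+ Me3SiF2− (TASF), DMF, 0.002 M, 0 °C to rt
Reagents that add atoms: none
Why: Fluoride attacks silicon and the 2-silylethyl sulfone fragments to ethylene and the benzylic sulfinate, whose sulfur displaces the activated secondary bromide at C10 (SN2) to give the sulfone directly, with no oxidation needed. Bromide exchange should interconvert the C10 epimers so both can close, and high dilution favours the eight-membered ring, which is pre-organised by the E alkene and the ortho-disubstituted arene.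

Step 14
Reactants: 19 cyclic β-keto sulfone
Product: 20 C1 O-tert-butyldimethylsilyl enol ether (C1=C10) of 19
Conditions: TBSOTf, Et3N, CH2Cl2, 0 °C
Reagents that add atoms: tert-butyldimethylsilyl trifluoromethanesulfonate CC(C)(C)[Si](C)(C)OS(=O)(=O)C(F)(F)F
Why: O-silylation of a β-keto sulfone occurs towards the sulfonyl-bearing carbon; it removes the acidic C10 hydrogen so that C20 becomes the only sulfonyl-activated sp3 C–H.

Step 15
Reactants: 20 C1 silyl enol ether of the cyclic sulfone
Product: 22 α-chloro β-keto sulfone: 19 with chlorine on C20 (C10 and C20 epimers), via C20-chloro silyl enol ether 21 (not isolated)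
Conditions: LiN(SiMe3)2, THF, −78 °C; C2Cl6; then HF·pyridine, 0 °C
Reagents that add atoms: hexachloroethane ClC(Cl)(Cl)C(Cl)(Cl)Cl
Why: Kinetic deprotonation of the β-silyloxy vinyl sulfone should occur at the benzylic α′-carbon C20 and not at the vinylogous C2 position (the same preference that vinylogous esters show); the sulfonyl carbanion is chlorinated by C2Cl6, and acidic fluoride then releases the ketone without starting the elimination.

Step 16
Reactants: 22 α-chloro β-keto sulfone
Product: 24 tetracyclic enone (4S,5R)-11,12,14-trimethoxy-1-oxoicetexa-6,8,10(20),11,13-pentaen-19,6-olide, via thiirane dioxide 23 (not isolated)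
Conditions: DBU, MeCN, 0 °C to rt
Reagents that add atoms: none
Why: Ramberg–Bäcklund rearrangement of a cyclic α-halo sulfone: DBU removes the C10 hydrogen, which is flanked by ketone and sulfone; the carbanion displaces chloride at benzylic C20 in a 3-exo-tet closure to the thiirane 1,1-dioxide, and cheletropic loss of SO2 gives the C10=C20 alkene. The net result is contraction of the eight-membered sulfone to seven-membered ring B. No stereocentre is formed: C10 and C20 become sp2, so their epimers converge, C4 and C5 are untouched, and the alkene geometry is dictated by the ring. Chemoselectivity requires carbon, not oxygen, of the enolate to attack C20; open-chain α′-halo β-keto sulfones can close through oxygen to 1,3-oxathiole dioxides, but here the eight-membered ring holds C20 out of the enolate plane and O-attack would create a bridgehead C1=C10 bond, so the out-of-plane C-attack should prevail. Regiochemistry is fixed by chlorine being on C20 and the only acidic hydrogen on C10, so no α-halo ketone with an enolisable C2 is ever present. The amidine base is not nucleophilic, and the lactone carbonyl is shielded by the quaternary C4.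

Step 17
Reactants: 24 tetracyclic enone
Product: 25 (1R,4S,5R)-1-hydroxy-11,12,14-trimethoxyicetexa-6,8,10(20),11,13-pentaen-19,6-olide
Conditions: NaBH4, CeCl3·7H2O, MeOH/CH2Cl2, −78 °C
Reagents that add atoms: none
Why: Luche reduction gives 1,2-addition only; hydride should attack C1 axially from the face that carries the C5 hydrogen and the C4 methyl, opposite the cis-fused lactone, which places the hydroxyl on the lactone face (1R).

Step 18
Reactants: 25 allylic alcohol trimethyl ether
Product: 26 (1R,4S,5R)-1-hydroxy-12-methoxy-11,14-dioxoicetexa-6,8,10(20),12-tetraen-19,6-olide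
Conditions: (NH4)2Ce(NO3)6, MeCN/H2O, 0 °C
Reagents that add atoms: water O
Why: Oxidative demethylation by tetravalent cerium converts the para-related C11 and C14 methyl ethers into the 1,4-quinone and leaves the C12 methyl ether as a vinylogous ester.

Step 19
Reactants: 26 12-methoxyquinone
Product: 27 (1R,4S,5R)-1,12-dihydroxy-11,14-dioxoicetexa-6,8,10(20),12-tetraen-19,6-olide
Conditions: Na2CO3 (aq.), THF, 0 °C to rt; pH 4 buffer
Reagents that add atoms: water O
Why: Addition–elimination of hydroxide at C12 of the vinylogous methyl ester gives the hydroxyquinone; the quinone carbon is much more electrophilic than the lactone carbonyl, which sits next to the quaternary C4.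

## Compound list

1 | 1,2,4-trimethoxybenzene | COc1ccc(OC)c(OC)c1 | starting material
2 | 2-(2,3,6-trimethoxyphenyl)propan-2-ol | COc1ccc(OC)c(C(C)(C)O)c1OC | intermediate
3 | 1,2,4-trimethoxy-3-(propan-2-yl)benzene | COc1ccc(OC)c(C(C)C)c1OC | intermediate
4 | 1-iodo-2,4,5-trimethoxy-3-(propan-2-yl)benzene | COc1cc(I)c(OC)c(C(C)C)c1OC | intermediate
5 | 2-iodo-3,5,6-trimethoxy-4-(propan-2-yl)benzaldehyde | COc1c(C=O)c(I)c(OC)c(C(C)C)c1OC | intermediate
6 | trimethyl[2-({[2-iodo-3,5,6-trimethoxy-4-(propan-2-yl)phenyl]methyl}sulfanyl)ethyl]silane | COc1c(CSCC[Si](C)(C)C)c(I)c(OC)c(C(C)C)c1OC | intermediate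
7 | trimethyl[2-({[2-iodo-3,5,6-trimethoxy-4-(propan-2-yl)phenyl]methyl}sulfonyl)ethyl]silane | COc1c(CS(=O)(=O)CC[Si](C)(C)C)c(I)c(OC)c(C(C)C)c1OC | intermediate
8 | 3-(trimethylsilyl)prop-2-ynal | C[Si](C)(C)C#CC=O | starting material
9 | 1-(triphenylphosphoranylidene)propan-2-one | CC(=O)C=P(c1ccccc1)(c1ccccc1)c1ccccc1 | starting material
10 | (3E)-6-(trimethylsilyl)hex-3-en-5-yn-2-one | CC(=O)/C=C/C#C[Si](C)(C)C | intermediate
11 | triisopropyl{[(3E)-6-(trimethylsilyl)hexa-1,3-dien-5-yn-2-yl]oxy}silane | C=C(O[Si](C(C)C)(C(C)C)C(C)C)/C=C/C#C[Si](C)(C)C | intermediate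
12 | 2-methylprop-2-enal (methacrolein) | CC(=C)C=O | starting material
13 | (1S,2R)-1-methyl-4-[(triisopropylsilyl)oxy]-2-[(trimethylsilyl)ethynyl]cyclohex-3-ene-1-carbaldehyde | O=C[C@@]1(C)CCC(O[Si](C(C)C)(C(C)C)C(C)C)=C[C@H]1C#C[Si](C)(C)C | intermediate
14 | (1S,2R)-1-methyl-4-[(triisopropylsilyl)oxy]-2-[(trimethylsilyl)ethynyl]cyclohex-3-ene-1-carboxylic acid | OC(=O)[C@@]1(C)CCC(O[Si](C(C)C)(C(C)C)C(C)C)=C[C@H]1C#C[Si](C)(C)C | intermediate
15 | (1S,2S)-2-ethynyl-1-methyl-4-[(triisopropylsilyl)oxy]cyclohex-3-ene-1-carboxylic acid | OC(=O)[C@@]1(C)CCC(O[Si](C(C)C)(C(C)C)C(C)C)=C[C@H]1C#C | intermediate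
16 | (3E,3aR,7aS)-7a-methyl-3-{[3,4,6-trimethoxy-5-(propan-2-yl)-2-({[2-(trimethylsilyl)ethyl]sulfonyl}methyl)phenyl]methylidene}-5-[(triisopropylsilyl)oxy]-3a,6,7,7a-tetrahydro-2-benzofuran-1(3H)-one | CC(C)c1c(OC)c(OC)c(CS(=O)(=O)CC[Si](C)(C)C)c(/C=C2/OC(=O)[C@@]3(C)CCC(O[Si](C(C)C)(C(C)C)C(C)C)=C[C@@H]23)c1OC | intermediate
17 | (3E,3aR,7aS)-4-bromo-7a-methyl-3-{[3,4,6-trimethoxy-5-(propan-2-yl)-2-({[2-(trimethylsilyl)ethyl]sulfonyl}methyl)phenyl]methylidene}-3a,4,7,7a-tetrahydro-2-benzofuran-1,5(3H,6H)-dione (C10 epimers) | CC(C)c1c(OC)c(OC)c(CS(=O)(=O)CC[Si](C)(C)C)c(/C=C2/OC(=O)[C@@]3(C)CCC(=O)C(Br)[C@@H]23)c1OC | intermediate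
18 | tris(dimethylamino)sulfonium salt of the benzylic sulfinate of 17 | CC(C)c1c(OC)c(OC)c(CS(=O)[O-])c(/C=C2/OC(=O)[C@@]3(C)CCC(=O)C(Br)[C@@H]23)c1OC.CN(C)[S+](N(C)C)N(C)C | intermediate
19 | (4S,5R) cyclic β-keto sulfone, SO2 bridging C10 and C20, 19,6-enol lactone, 11,12,14-trimethyl ether (C10 epimers) | CC(C)c1c(OC)c(OC)c2c(C=C3OC(=O)[C@@]4(C)CCC(=O)C(S(=O)(=O)C2)[C@@H]34)c1OC | intermediate
20 | C1 O-tert-butyldimethylsilyl enol ether (C1=C10) of 19 | CC(C)c1c(OC)c(OC)c2c(C=C3OC(=O)[C@@]4(C)CCC(O[Si](C)(C)C(C)(C)C)=C(S(=O)(=O)C2)[C@@H]34)c1OC | intermediate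
21 | C20-chloro derivative of 20 (C20 epimers) | CC(C)c1c(OC)c(OC)c2c(C=C3OC(=O)[C@@]4(C)CCC(O[Si](C)(C)C(C)(C)C)=C(S(=O)(=O)C2Cl)[C@@H]34)c1OC | intermediate
22 | (4S,5R) α-chloro β-keto sulfone bridging C10 and C20 (C10 and C20 epimers) | CC(C)c1c(OC)c(OC)c2c(C=C3OC(=O)[C@@]4(C)CCC(=O)C(S(=O)(=O)C2Cl)[C@@H]34)c1OC | intermediate
23 | thiirane 1,1-dioxide spanning C10 and C20 | CC(C)c1c(OC)c(OC)c2c(C=C3OC(=O)[C@@]4(C)CCC(=O)C5(C2S5(=O)=O)[C@@H]34)c1OC | intermediate
24 | (4S,5R)-11,12,14-trimethoxy-1-oxoicetexa-6,8,10(20),11,13-pentaen-19,6-olide | CC(C)c1c(OC)c(OC)c2c(C=C3OC(=O)[C@@]4(C)CCC(=O)C(=C2)[C@@H]34)c1OC | intermediate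
25 | (1R,4S,5R)-1-hydroxy-11,12,14-trimethoxyicetexa-6,8,10(20),11,13-pentaen-19,6-olide | CC(C)c1c(OC)c(OC)c2c(C=C3OC(=O)[C@@]4(C)CC[C@@H](O)C(=C2)[C@@H]34)c1OC | intermediate
26 | (1R,4S,5R)-1-hydroxy-12-methoxy-11,14-dioxoicetexa-6,8,10(20),12-tetraen-19,6-olide | CC(C)C1=C(OC)C(=O)C2=C(C=C3OC(=O)[C@@]4(C)CC[C@@H](O)C(=C2)[C@@H]34)C1=O | intermediate
27 | (1R,4S,5R)-1,12-dihydroxy-11,14-dioxoicetexa-6,8,10(20),12-tetraen-19,6-olide | CC(C)C1=C(O)C(=O)C2=C(C=C3OC(=O)[C@@]4(C)CC[C@@H](O)C(=C2)[C@@H]34)C1=O | target

## Step count and least certain steps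

Total: 19 steps. Longest linear sequence: 15 steps (steps 1–6, then 11–19); the ring A branch (steps 7–10) joins at step 11.

Step 16 (key step). The most likely failure is closure of the enolate through oxygen onto C20, giving a fused 1,3-oxathiole dioxide, or a closure so slow (the carbanion is doubly stabilised) that the chloro sulfone decomposes first. Fallback: close ring B by a carbon–carbon aldol condensation. It sets out from 15 and 5 and returns at 24. Coupling of 15 with aldehyde 5 under the conditions of step 11 should give the aryl aldehyde enol lactone F1. TiCl4 in CH2Cl2 at −78 °C should then bring about an intramolecular Mukaiyama aldol addition of the C1=C10 silyl enol ether to the C20 aldehyde, giving the β-hydroxy ketone F2. Mesylation and DBU would eliminate to 24.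

Step 15. Metalation may not be selective: removal of an allylic C2 hydrogen, incomplete deprotonation of the hindered benzylic position, or a second chlorination by proton exchange. Fallback: take C10 out of play by reduction instead of silylation. It sets out from 19 and returns at 22. NaBH4 should give the β-hydroxy sulfone F3. Two equivalents of LiN(SiMe3)2 form the alkoxide and then the benzylic carbanion, the only acidic C–H left, and C2Cl6 gives the chloro alcohol F4. Oxidation with the periodinane DMP then gives 22.

Step 13. The sulfinate is a modest nucleophile, so intermolecular alkylation, O-alkylation to a sulfinate ester, or fluoride-induced loss of HBr may outrun the eight-membered closure. Fallback: form both carbon–sulfur bonds with sulfide and oxidise afterwards. It sets out from 5 and 15 and returns at 19. NaBH4 reduces 5 to the iodo benzyl alcohol F5, which is coupled with 15 as in step 11 to the enol lactone alcohol F6. MsCl, Et3N and LiCl give the benzylic chloride F7, and NBS gives the bromo ketone chloride F8. Anhydrous Na2S in DMF at high dilution closes the cyclic sulfide F9, and (NH4)6Mo7O24/H2O2 oxidises it to 19.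

Step 11. Oxidative addition of the di-ortho-substituted, electron-rich aryl iodide may be slow, so cycloisomerisation of the acid without arylation or direct alkynylation of the arene could take over. Fallback: couple and cyclise in separate steps and correct the geometry with light. It sets out from 15 and 7 and returns at 16. Sonogashira coupling (Pd(PPh3)2Cl2, CuI, Et3N) gives the aryl alkynoic acid F10. AgNO3-catalysed 5-exo-dig cyclisation gives the Z enol lactone F11 by anti addition of O–H. Irradiation at 365 nm should establish an E/Z mixture from which 16 is separated and F11 recycled.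

Step 9. Facial selectivity with this 1,3-disubstituted diene, or the endo preference that makes formyl and alkynyl cis, may be eroded. Fallback: give up catalytic induction and resolve. It sets out from 11 and 12 and returns at 15. Cycloaddition with EtAlCl2 gives racemic 13, step 10 gives racemic 15, and crystallisation with one enantiomer of 1-phenylethylamine gives the salt F12 of the (1S,2S) acid, which also rejects the trans diastereomer. Acidification returns 15 (the enantiomer of the amine that crystallises with this acid is fixed in a first screen).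

Further compounds

F1 | step 16 | (3E,3aR,7aS) enol lactone silyl enol ether with a formyl group on the aryl ring at C9 (C20 aldehyde) | CC(C)c1c(OC)c(OC)c(C=O)c(/C=C2/OC(=O)[C@@]3(C)CCC(O[Si](C(C)C)(C(C)C)C(C)C)=C[C@@H]23)c1OC
F2 | step 16 | tetracyclic β-hydroxy ketone, C10–C20 bond formed, hydroxyl on C20 (C10 and C20 epimers) | CC(C)c1c(OC)c(OC)c2c(C=C3OC(=O)[C@@]4(C)CCC(=O)C(C2O)[C@@H]34)c1OC
F3 | step 15 | cyclic β-hydroxy sulfone, C1 alcohol of 19 (C1 and C10 epimers) | CC(C)c1c(OC)c(OC)c2c(C=C3OC(=O)[C@@]4(C)CCC(O)C(S(=O)(=O)C2)[C@@H]34)c1OC
F4 | step 15 | C20-chloro cyclic β-hydroxy sulfone (epimers) | CC(C)c1c(OC)c(OC)c2c(C=C3OC(=O)[C@@]4(C)CCC(O)C(S(=O)(=O)C2Cl)[C@@H]34)c1OC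
F5 | step 13 | [2-iodo-3,5,6-trimethoxy-4-(propan-2-yl)phenyl]methanol | COc1c(CO)c(I)c(OC)c(C(C)C)c1OC
F6 | step 13 | (3E,3aR,7aS) enol lactone silyl enol ether with hydroxymethyl on the aryl ring at C9 | CC(C)c1c(OC)c(OC)c(CO)c(/C=C2/OC(=O)[C@@]3(C)CCC(O[Si](C(C)C)(C(C)C)C(C)C)=C[C@@H]23)c1OC
F7 | step 13 | (3E,3aR,7aS) enol lactone silyl enol ether with chloromethyl on the aryl ring at C9 | CC(C)c1c(OC)c(OC)c(CCl)c(/C=C2/OC(=O)[C@@]3(C)CCC(O[Si](C(C)C)(C(C)C)C(C)C)=C[C@@H]23)c1OC
F8 | step 13 | C10 bromo ketone with chloromethyl on the aryl ring at C9 (C10 epimers) | CC(C)c1c(OC)c(OC)c(CCl)c(/C=C2/OC(=O)[C@@]3(C)CCC(=O)C(Br)[C@@H]23)c1OC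
F9 | step 13 | cyclic α-keto sulfide, sulfur bridging C10 and C20 (C10 epimers) | CC(C)c1c(OC)c(OC)c2c(C=C3OC(=O)[C@@]4(C)CCC(=O)C(SC2)[C@@H]34)c1OC
F10 | step 11 | (1S,2S)-2-(arylethynyl)-1-methyl-4-[(triisopropylsilyl)oxy]cyclohex-3-ene-1-carboxylic acid, aryl = 3,4,6-trimethoxy-5-(propan-2-yl)-2-({[2-(trimethylsilyl)ethyl]sulfonyl}methyl)phenyl | OC(=O)[C@@]1(C)CCC(O[Si](C(C)C)(C(C)C)C(C)C)=C[C@H]1C#Cc1c(CS(=O)(=O)CC[Si](C)(C)C)c(OC)c(OC)c(C(C)C)c1OC
F11 | step 11 | (3Z,3aR,7aS) isomer of 16 (aryl cis to the ring oxygen) | CC(C)c1c(OC)c(OC)c(CS(=O)(=O)CC[Si](C)(C)C)c(\C=C2/OC(=O)[C@@]3(C)CCC(O[Si](C(C)C)(C(C)C)C(C)C)=C[C@@H]23)c1OC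
F12 | step 9 | 1-phenylethylammonium salt of 15 (the amine is written without its stereodescriptor) | CC([NH3+])c1ccccc1.[O-]C(=O)[C@@]1(C)CCC(O[Si](C(C)C)(C(C)C)C(C)C)=C[C@H]1C#C
A1 | alternative 1 | ring-A-fused 6-acetoxy-2H-pyran-3(6H)-one (methyl ester at C4, silyl ether at C1) | COC(=O)[C@@]1(C)CC[C@@H](O[Si](C)(C)C(C)(C)C)C2=C1C(=O)COC2OC(C)=O
A2 | alternative 1 | 2-methoxy-3-(propan-2-yl)-1,4-benzoquinone | CC(C)C1=C(OC)C(=O)C=CC1=O
A3 | alternative 1 | oxygen-bridged tetracyclic hydroquinone | COC(=O)[C@@]1(C)CC[C@@H](O[Si](C)(C)C(C)(C)C)C2=C1C(=O)[C@@H]3O[C@H]2c2c(O)c(OC)c(C(C)C)c(O)c23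
A4 | alternative 2 | 5-(arylmethyl)-5-(menthyloxy)-3-methylfuran-2(5H)-one carrying the 2-silyloxydiene on the aryl ring (menthyl is written without stereodescriptors here and in A5) | CC(C)c1c(OC)c(OC)c(CC=C(O[Si](C)(C)C(C)(C)C)C=C)c(C[C@@]2(OC3CC(C)CCC3C(C)C)OC(=O)C(C)=C2)c1OC
A5 | alternative 2 | tetracyclic cycloadduct (C1 silyl enol ether, C6 menthyl ketal) | CC(C)c1c(OC)c(OC)c2c(C[C@@]3(OC5CC(C)CCC5C(C)C)OC(=O)[C@@]4(C)CC=C(O[Si](C)(C)C(C)(C)C)[C@@H](C2)[C@@H]34)c1OC
A6 | alternative 3 | eight-membered aryl lactone with the C5 tosylhydrazone on C4, fused to the quinone bisketal | CC(C)C1=C(OC)C(OC)(OC)c2cc3c(cc2C1(OC)OC)OC(=O)[C@](C)(C=NNS(=O)(=O)c2ccc(C)cc2)CC[C@H]3O[Si](C)(C)C(C)(C)C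
A7 | alternative 3 | quinone bis(dimethyl ketal) of the O-methyl, O-silyl target | CC(C)C1=C(OC)C(OC)(OC)C2=C(C=C3OC(=O)[C@@]4(C)CC[C@@H](O[Si](C)(C)C(C)(C)C)C(=C2)[C@@H]34)C1(OC)OC
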